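The plan cuts the biaryl bond C2–C1′ between ring A and the resorcinol ring B. On either side of that bond sit C7, attached to C1 of ring A, and the oxygen on C2′ of ring B. Joined to each other, they make an aryl ester whose carbonyl carbon is C7. Palladium-catalysed intramolecular C–H arylation across this ester forges C2–C1′ and closes a benzo[c]chromen-6-one in one operation. The precursor is a 3-(methoxymethoxy)phenyl 2-chlorobenzoate that already carries the C6 arylalkyne and the silylated C5 hydroxymethyl group. Two aryllithium additions then convert the lactone carbonyl into the triaryl C7 and release the 2′-OH. One mild acid treatment unmasks the target.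

Key step: step 11

Numbering: ring A is C1 (bears C7), C2 (bears ring B), C3–H, C4–H, C5 (CH2OH), C6 (alkyne). Ring B is C1′ (bonded to C2), C2′–OH, C4′–OH. The target has no stereocentre, and its exocyclic C=C has no geometry because the dienone ring is symmetric.

Assumption: the open quinone methide drawn is taken as the stable form of the target; its ring-closed isomer, a 6,6-diaryl-6H-benzo[c]chromene formed through the 2′-OH, would interconvert with it through the C7 cation under acid.

Design of the precursor:
- **MOM acetals on every phenol oxygen.** Fourfold demethylation of methyl ethers with a boron halide would also attack the benzylic C5–O bond. It would also hold the C7 cation under strongly Lewis-acidic conditions next to the alkyne and ring B. MOM tolerates base, palladium and aryllithium, leaves together with TBS in one mild acid step, and crowds the unwanted C–H site of ring B more than methyl does.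
- **Chlorine at C2.** It stays inert while the C6 triflate is coupled.
- **Alkyne installed at the aldehyde stage.** The triflate is then most activated and least hindered.

Step 1
Reactants: 1 resorcinol
Product: 2 3-(methoxymethoxy)phenol
Conditions: MOMCl (1 equiv), i-Pr2NEt, 1 in excess (2 equiv), THF, 0 °C to rt
Reagents that add atoms: chloromethyl methyl ether (MOMCl), COCCl
Why: Williamson-type O-alkylation with a chloromethyl ether; the excess of diol keeps double protection low and unreacted 1 washes out with water.

Step 2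
Reactants: 3 2-chloro-6-hydroxybenzoic acid; 2 3-(methoxymethoxy)phenol
Product: 4 3-(methoxymethoxy)phenyl 2-chloro-6-hydroxybenzoate
Conditions: DCC, DMAP (cat.), CH2Cl2, 0 °C to rt
Reagents that add atoms: none
Why: Steglich esterification, the usual entry to depside-type aryl esters of 2,6-disubstituted salicylic acids; the acid's own phenol is hydrogen-bonded and hindered, so phenol 2 should be acylated in preference.

Step 3
Reactants: 4 3-(methoxymethoxy)phenyl 2-chloro-6-hydroxybenzoate
Product: 5 3-(methoxymethoxy)phenyl 6-chloro-3-formyl-2-hydroxybenzoate (CHO on ring A C5)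
Conditions: MgCl2 (anhydrous), Et3N, (CH2O)n, MeCN, 80 °C; cold 1 M HCl work-up
Reagents that add atoms: formaldehyde (from paraformaldehyde), C=O
Why: Casnati–Skattebøl magnesium-mediated ortho-formylation, in which only the ring with a free phenol forms the magnesium phenoxide and C5 is its only open ortho carbon, so C3 and ring B stay untouched while the two ortho substituents shield the aryl ester.

Step 4
Reactants: 5 3-(methoxymethoxy)phenyl 6-chloro-3-formyl-2-hydroxybenzoate
Product: 6 3-(methoxymethoxy)phenyl 6-chloro-3-formyl-2-(trifluoromethylsulfonyloxy)benzoate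
Conditions: Tf2O, pyridine, CH2Cl2, −10 to 0 °C
Reagents that add atoms: triflic anhydride, O=S(=O)(OS(=O)(=O)C(F)(F)F)C(F)(F)F
Why: O-sulfonylation of an acidic salicylaldehyde-type phenol; the cold, pyridine-buffered medium should spare the MOM acetal, the aldehyde and the aryl ester.

Step 5
Reactants: 7 4-bromophenol
Product: 8 1-bromo-4-(methoxymethoxy)benzene
Conditions: MOMCl, i-Pr2NEt, CH2Cl2, 0 °C to rt
Reagents that add atoms: chloromethyl methyl ether (MOMCl), COCCl
Why: Williamson-type O-alkylation of a single phenol; 8 serves both as the source of the alkyne partner and as the aryllithium precursor.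

Step 6
Reactants: 8 1-bromo-4-(methoxymethoxy)benzene; 9 ethynyltrimethylsilane
Product: 10 {[4-(methoxymethoxy)phenyl]ethynyl}trimethylsilane
Conditions: Pd(PhCN)2Cl2 (cat.), P(t-Bu)3 (cat.), CuI (cat.), i-Pr2NH, dioxane, rt
Reagents that add atoms: none
Why: Sonogashira coupling; the bulky electron-rich trialkylphosphine allows oxidative addition into an electron-rich aryl bromide at room temperature.

Step 7
Reactants: 10 {[4-(methoxymethoxy)phenyl]ethynyl}trimethylsilane
Product: 11 1-ethynyl-4-(methoxymethoxy)benzene
Conditions: K2CO3 (cat.), MeOH, rt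
Reagents that add atoms: none
Why: methoxide-catalysed protiodesilylation of an alkynylsilane, to which the MOM acetal is inert.

Step 8
Reactants: 6 3-(methoxymethoxy)phenyl 6-chloro-3-formyl-2-(trifluoromethylsulfonyloxy)benzoate; 11 1-ethynyl-4-(methoxymethoxy)benzene
Product: 12 3-(methoxymethoxy)phenyl 6-chloro-3-formyl-2-{[4-(methoxymethoxy)phenyl]ethynyl}benzoate
Conditions: PdCl2(PPh3)2 (cat.), CuI (cat.), Et3N, DMF, rt to 40 °C
Reagents that add atoms: none
Why: Sonogashira coupling in which triphenylphosphine-ligated palladium prefers C–OTf, here activated by two ortho carbonyl groups, over C–Cl, and a tertiary amine avoids condensation with the aldehyde.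

Step 9
Reactants: 12 3-(methoxymethoxy)phenyl 6-chloro-3-formyl-2-{[4-(methoxymethoxy)phenyl]ethynyl}benzoate
Product: 13 3-(methoxymethoxy)phenyl 6-chloro-3-(hydroxymethyl)-2-{[4-(methoxymethoxy)phenyl]ethynyl}benzoate
Conditions: NaBH4, THF/MeOH, −10 °C
Reagents that add atoms: none
Why: chemoselective borohydride 1,2-reduction of the aldehyde; the di-ortho-substituted aryl ester is too hindered to react at this temperature, and its meta relation to C5 rules out lactonisation.

Step 10
Reactants: 13 3-(methoxymethoxy)phenyl 6-chloro-3-(hydroxymethyl)-2-{[4-(methoxymethoxy)phenyl]ethynyl}benzoate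
Product: 14 3-(methoxymethoxy)phenyl 3-[(tert-butyldimethylsilyloxy)methyl]-6-chloro-2-{[4-(methoxymethoxy)phenyl]ethynyl}benzoate
Conditions: TBSCl, imidazole, CH2Cl2, rt
Reagents that add atoms: tert-butyldimethylsilyl chloride (TBSCl), CC(C)(C)[Si](C)(C)Cl
Why: imidazole-promoted silylation of a primary alcohol, which blocks hydroalkoxylation of the neighbouring alkyne and ester exchange in the hot basic key step.

Step 11
Reactants: 14 3-(methoxymethoxy)phenyl 3-[(tert-butyldimethylsilyloxy)methyl]-6-chloro-2-{[4-(methoxymethoxy)phenyl]ethynyl}benzoate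
Product: 15 8-[(tert-butyldimethylsilyloxy)methyl]-3-(methoxymethoxy)-7-{[4-(methoxymethoxy)phenyl]ethynyl}-6H-benzo[c]chromen-6-one
Conditions: Pd(OAc)2 (10 mol %), PCy3·HBF4 (20 mol %), PivOH (30 mol %), dry K2CO3, DMA (0.02 M), 120 °C
Reagents that add atoms: none
Why: Zerovalent palladium carrying PCy3 inserts into the C2–Cl bond, which the ortho ester carbonyl activates, pivalate then replaces chloride and removes the ring-B hydrogen para to OMOM by concerted metalation–deprotonation, and reductive elimination from the seven-membered palladacycle forms C2–C1′. The closest known reaction type is the palladium-catalysed intramolecular direct arylation of aryl 2-halobenzoates to benzo[c]chromen-6-ones, and trialkylphosphine/pivalate systems are established for aryl chlorides in such closures. The single new ring, the six-membered lactone, closes by aryl–aryl bond formation across the ester tether once the ester has turned into its E rotamer, which the temperature permits. No stereocentre is created. Site selectivity between the two C–H bonds ortho to the ester oxygen is required, and the inner one is crowded by the OMOM group and would push that group into the bay region facing H3 of ring A, so the outer C–H should react and give the 2′,4′-dioxygenation pattern. The C6 alkyne lies on the far side of C1 from the C2–Pd bond and is too remote for intramolecular insertion, dilution disfavours its intermolecular insertion, and an aryl ester cannot shed its O-substituent to form an isocoumarin.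

Step 12
Reactants: 15 8-[(tert-butyldimethylsilyloxy)methyl]-3-(methoxymethoxy)-7-{[4-(methoxymethoxy)phenyl]ethynyl}-6H-benzo[c]chromen-6-one; 8 1-bromo-4-(methoxymethoxy)benzene
Product: 18 {4-[(tert-butyldimethylsilyloxy)methyl]-2′-hydroxy-4′-(methoxymethoxy)-3-{[4-(methoxymethoxy)phenyl]ethynyl}biphenyl-2-yl}bis[4-(methoxymethoxy)phenyl]methanol, via 4-(methoxymethoxy)phenyllithium 16 (not isolated), via ring-opened lithium keto phenolate 17 (not isolated)
Conditions: 8 (4.5 equiv), n-BuLi (4.3 equiv), THF, −78 °C; then 15, −78 to 0 °C; aq. NH4Cl; Et3N-deactivated silica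
Reagents that add atoms: none
Why: bromine–lithium exchange followed by twofold 1,2-addition of an aryllithium to a lactone, in which the first adduct collapses to ketone 17 with release of the ring-B phenoxide and the non-enolisable carbonyl beside the slim alkyne takes up a second aryl group on warming, while the electron-rich alkyne, the MOM acetals and the TBS ether are inert.

Step 13
Reactants: 18 {4-[(tert-butyldimethylsilyloxy)methyl]-2′-hydroxy-4′-(methoxymethoxy)-3-{[4-(methoxymethoxy)phenyl]ethynyl}biphenyl-2-yl}bis[4-(methoxymethoxy)phenyl]methanol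
Product: 20 selaginellin F, via fully deprotected triaryl carbinol 19 (not isolated)
Conditions: 2 M aq. HCl, MeOH/THF, 40 °C; then aq. NaHCO3 to pH 6–7
Reagents that add atoms: none
Why: acid-catalysed solvolysis of the four MOM acetals and the TBS ether (methanol traps the formaldehyde units) gives 19, whose C7–OH ionises in SN1 fashion to a cation stabilised by two para-hydroxyphenyl groups, and loss of a phenolic proton on neutralisation completes an E1-type dehydration to the quinone methide; capture of the cation by methanol or the 2′-OH is reversible, and C6′, meta to both ring-B oxygens, is too poor a nucleophile for Friedel–Crafts closure to a fluorene.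

Compound list
1 | resorcinol | Oc1cccc(O)c1 | starting material
2 | 3-(methoxymethoxy)phenol | COCOc1cccc(O)c1 | intermediate
3 | 2-chloro-6-hydroxybenzoic acid | O=C(O)c1c(O)cccc1Cl | starting material
4 | 3-(methoxymethoxy)phenyl 2-chloro-6-hydroxybenzoate | COCOc1cccc(OC(=O)c2c(O)cccc2Cl)c1 | intermediate
5 | 3-(methoxymethoxy)phenyl 6-chloro-3-formyl-2-hydroxybenzoate | COCOc1cccc(OC(=O)c2c(O)c(C=O)ccc2Cl)c1 | intermediate
6 | 3-(methoxymethoxy)phenyl 6-chloro-3-formyl-2-(trifluoromethylsulfonyloxy)benzoate | COCOc1cccc(OC(=O)c2c(OS(=O)(=O)C(F)(F)F)c(C=O)ccc2Cl)c1 | intermediate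
7 | 4-bromophenol | Oc1ccc(Br)cc1 | starting material
8 | 1-bromo-4-(methoxymethoxy)benzene | COCOc1ccc(Br)cc1 | intermediate
9 | ethynyltrimethylsilane | C#C[Si](C)(C)C | starting material
10 | {[4-(methoxymethoxy)phenyl]ethynyl}trimethylsilane | COCOc1ccc(C#C[Si](C)(C)C)cc1 | intermediate
11 | 1-ethynyl-4-(methoxymethoxy)benzene | C#Cc1ccc(OCOC)cc1 | intermediate
12 | 3-(methoxymethoxy)phenyl 6-chloro-3-formyl-2-{[4-(methoxymethoxy)phenyl]ethynyl}benzoate | COCOc1ccc(C#Cc2c(C=O)ccc(Cl)c2C(=O)Oc2cccc(OCOC)c2)cc1 | intermediate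
13 | 3-(methoxymethoxy)phenyl 6-chloro-3-(hydroxymethyl)-2-{[4-(methoxymethoxy)phenyl]ethynyl}benzoate | COCOc1ccc(C#Cc2c(CO)ccc(Cl)c2C(=O)Oc2cccc(OCOC)c2)cc1 | intermediate
14 | 3-(methoxymethoxy)phenyl 3-[(tert-butyldimethylsilyloxy)methyl]-6-chloro-2-{[4-(methoxymethoxy)phenyl]ethynyl}benzoate (key-step precursor) | COCOc1ccc(C#Cc2c(CO[Si](C)(C)C(C)(C)C)ccc(Cl)c2C(=O)Oc2cccc(OCOC)c2)cc1 | intermediate
15 | 8-[(tert-butyldimethylsilyloxy)methyl]-3-(methoxymethoxy)-7-{[4-(methoxymethoxy)phenyl]ethynyl}-6H-benzo[c]chromen-6-one (key-step product) | COCOc1ccc(C#Cc2c(CO[Si](C)(C)C(C)(C)C)ccc3c2C(=O)Oc2cc(OCOC)ccc2-3)cc1 | intermediate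
16 | 4-(methoxymethoxy)phenyllithium | [Li]c1ccc(OCOC)cc1 | intermediate
17 | lithium 2-{4-[(tert-butyldimethylsilyloxy)methyl]-2-[4-(methoxymethoxy)benzoyl]-3-{[4-(methoxymethoxy)phenyl]ethynyl}phenyl}-5-(methoxymethoxy)phenolate | COCOc1ccc(C#Cc2c(CO[Si](C)(C)C(C)(C)C)ccc(-c3ccc(OCOC)cc3[O-])c2C(=O)c2ccc(OCOC)cc2)cc1.[Li+] | intermediate
18 | {4-[(tert-butyldimethylsilyloxy)methyl]-2′-hydroxy-4′-(methoxymethoxy)-3-{[4-(methoxymethoxy)phenyl]ethynyl}biphenyl-2-yl}bis[4-(methoxymethoxy)phenyl]methanol | COCOc1ccc(C#Cc2c(CO[Si](C)(C)C(C)(C)C)ccc(-c3ccc(OCOC)cc3O)c2C(O)(c2ccc(OCOC)cc2)c2ccc(OCOC)cc2)cc1 | intermediate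
19 | {2′,4′-dihydroxy-4-(hydroxymethyl)-3-[(4-hydroxyphenyl)ethynyl]biphenyl-2-yl}bis(4-hydroxyphenyl)methanol | OCc1ccc(-c2ccc(O)cc2O)c(C(O)(c2ccc(O)cc2)c2ccc(O)cc2)c1C#Cc1ccc(O)cc1 | intermediate
20 | selaginellin F | O=C1C=CC(=C(c2ccc(O)cc2)c2c(-c3ccc(O)cc3O)ccc(CO)c2C#Cc2ccc(O)cc2)C=C1 | target

Total step count: 13. Longest linear sequence: 10 (steps 1, 2, 3, 4, 8, 9, 10, 11, 12, 13).

Steps most likely to fail

**Step 11.**
- What may go wrong: oxidative addition into C2–Cl may be slow, and the ester may stay in its extended Z rotamer. Hydrodechlorination, carbonate-induced loss of the aryl ester, insertion of the alkyne of a second molecule into the aryl–palladium bond, or metalation at the C–H between the two oxygens could then take over.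
- Fallback: it sets out from 14 and comes back at 20, making the same bond intermolecularly. Commercial 4-bromoresorcinol is protected twice (MOMCl, i-Pr2NEt) to 1-bromo-2,4-bis(methoxymethoxy)benzene F1. Bromine–lithium exchange (n-BuLi, −78 °C) and quenching with B(Oi-Pr)3 turn it into [2,4-bis(methoxymethoxy)phenyl]boronic acid F2. Suzuki–Miyaura coupling of F2 with chloride 14 (Pd(OAc)2, SPhos, K3PO4, dioxane, 90 °C) should give 3-(methoxymethoxy)phenyl 4-[(tert-butyldimethylsilyloxy)methyl]-2′,4′-bis(methoxymethoxy)-3-{[4-(methoxymethoxy)phenyl]ethynyl}biphenyl-2-carboxylate F3. Excess 16 displaces the aryloxide of this activated ester and adds a second time, giving {4-[(tert-butyldimethylsilyloxy)methyl]-2′,4′-bis(methoxymethoxy)-3-{[4-(methoxymethoxy)phenyl]ethynyl}biphenyl-2-yl}bis[4-(methoxymethoxy)phenyl]methanol F4. The conditions of step 13 convert F4 through 19 into 20.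

**Step 12.**
- What may go wrong: the sequence may stop after the first addition. The lactolate may be slow to collapse, or the di-ortho-substituted ketone, further deactivated by the neighbouring phenoxide, may resist the second aryllithium.
- Fallback: it sets out from 15 and comes back at 20, staging the two additions. About one equivalent of 16 at −78 °C followed by an NH4Cl quench should give {4-[(tert-butyldimethylsilyloxy)methyl]-2′-hydroxy-4′-(methoxymethoxy)-3-{[4-(methoxymethoxy)phenyl]ethynyl}biphenyl-2-yl}[4-(methoxymethoxy)phenyl]methanone F5. Capping the phenol (MOMCl, i-Pr2NEt) removes the negative charge and gives {4-[(tert-butyldimethylsilyloxy)methyl]-2′,4′-bis(methoxymethoxy)-3-{[4-(methoxymethoxy)phenyl]ethynyl}biphenyl-2-yl}[4-(methoxymethoxy)phenyl]methanone F6. The less basic, more oxophilic organocerium reagent made from 16 and CeCl3 (THF, −78 to 0 °C) adds to F6 and gives the carbinol F4 already met above. The conditions of step 13 then deliver 20.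

**Step 3.**
- What may go wrong: formylation of the electron-poor, ester-chelated magnesium phenoxide may be sluggish. Over the long reaction time the methoxide generated could exchange with the aryl ester.
- Fallback: it sets out from 4 and comes back at 14, bringing in C5–CH2O at the alcohol level without any nucleophilic by-product. Phenylboronic-acid-templated ortho-hydroxymethylation (PhB(OH)2, (CH2O)n, cat. propionic acid, toluene, azeotropic removal of water) should give 3-(methoxymethoxy)phenyl 7-chloro-2-phenyl-4H-1,3,2-benzodioxaborinine-8-carboxylate F7. Boronate exchange with propane-1,3-diol frees 3-(methoxymethoxy)phenyl 6-chloro-2-hydroxy-3-(hydroxymethyl)benzoate F8. Selective silylation of the primary alcohol (TBSCl, imidazole, 0 °C) gives 3-(methoxymethoxy)phenyl 3-[(tert-butyldimethylsilyloxy)methyl]-6-chloro-2-hydroxybenzoate F9. Triflation (Tf2O, pyridine) gives 3-(methoxymethoxy)phenyl 3-[(tert-butyldimethylsilyloxy)methyl]-6-chloro-2-(trifluoromethylsulfonyloxy)benzoate F10. Sonogashira coupling of F10 with 11 (PdCl2(PPh3)2, CuI, Et3N, DMF, 60 °C) gives 14 directly.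

Further compounds
F1 | step 11 | 1-bromo-2,4-bis(methoxymethoxy)benzene | COCOc1ccc(Br)c(OCOC)c1
F2 | step 11 | [2,4-bis(methoxymethoxy)phenyl]boronic acid | COCOc1ccc(B(O)O)c(OCOC)c1
F3 | step 11 | 3-(methoxymethoxy)phenyl 4-[(tert-butyldimethylsilyloxy)methyl]-2′,4′-bis(methoxymethoxy)-3-{[4-(methoxymethoxy)phenyl]ethynyl}biphenyl-2-carboxylate | COCOc1ccc(C#Cc2c(CO[Si](C)(C)C(C)(C)C)ccc(-c3ccc(OCOC)cc3OCOC)c2C(=O)Oc2cccc(OCOC)c2)cc1
F4 | step 11 | {4-[(tert-butyldimethylsilyloxy)methyl]-2′,4′-bis(methoxymethoxy)-3-{[4-(methoxymethoxy)phenyl]ethynyl}biphenyl-2-yl}bis[4-(methoxymethoxy)phenyl]methanol | COCOc1ccc(C#Cc2c(CO[Si](C)(C)C(C)(C)C)ccc(-c3ccc(OCOC)cc3OCOC)c2C(O)(c2ccc(OCOC)cc2)c2ccc(OCOC)cc2)cc1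
F5 | step 12 | {4-[(tert-butyldimethylsilyloxy)methyl]-2′-hydroxy-4′-(methoxymethoxy)-3-{[4-(methoxymethoxy)phenyl]ethynyl}biphenyl-2-yl}[4-(methoxymethoxy)phenyl]methanone | COCOc1ccc(C#Cc2c(CO[Si](C)(C)C(C)(C)C)ccc(-c3ccc(OCOC)cc3O)c2C(=O)c2ccc(OCOC)cc2)cc1
F6 | step 12 | {4-[(tert-butyldimethylsilyloxy)methyl]-2′,4′-bis(methoxymethoxy)-3-{[4-(methoxymethoxy)phenyl]ethynyl}biphenyl-2-yl}[4-(methoxymethoxy)phenyl]methanone | COCOc1ccc(C#Cc2c(CO[Si](C)(C)C(C)(C)C)ccc(-c3ccc(OCOC)cc3OCOC)c2C(=O)c2ccc(OCOC)cc2)cc1
F7 | step 3 | 3-(methoxymethoxy)phenyl 7-chloro-2-phenyl-4H-1,3,2-benzodioxaborinine-8-carboxylate | COCOc1cccc(OC(=O)c2c(Cl)ccc3c2OB(c2ccccc2)OC3)c1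
F8 | step 3 | 3-(methoxymethoxy)phenyl 6-chloro-2-hydroxy-3-(hydroxymethyl)benzoate | COCOc1cccc(OC(=O)c2c(O)c(CO)ccc2Cl)c1
F9 | step 3 | 3-(methoxymethoxy)phenyl 3-[(tert-butyldimethylsilyloxy)methyl]-6-chloro-2-hydroxybenzoate | COCOc1cccc(OC(=O)c2c(O)c(CO[Si](C)(C)C(C)(C)C)ccc2Cl)c1
F10 | step 3 | 3-(methoxymethoxy)phenyl 3-[(tert-butyldimethylsilyloxy)methyl]-6-chloro-2-(trifluoromethylsulfonyloxy)benzoate | COCOc1cccc(OC(=O)c2c(OS(=O)(=O)C(F)(F)F)c(CO[Si](C)(C)C(C)(C)C)ccc2Cl)c1
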